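**Plan**
1. Labels: ring A is the resorcinol ring (C1 styryl, C2 benzyl, C3 OH, C5 OH), ring B the guaiacyl ring, ring C the catechol ring, and C7 the diarylmethane CH2.
2. Retrosynthetic cuts, in order: C7–C1'' (to ring C), then C2–C7 (a formyl carbon), then C1–C(alpha) of the stilbene. All three rings are bought.
3. Enabling feature: C7 sits on C2 of ring A directly beside the C3 oxygen. The unit O3–C3–C2–C7 can therefore be unmasked as an ortho-quinone methide whose only rearomatising acceptor site is C7, and a metalated ring C adds there through its ipso carbon.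
4. Forward order: a Heck reaction joins B to A and a Vilsmeier–Haack formylation puts C7 on C2. Three Boc groups then mask the phenols (the C3 one is also the trigger) and reduction sets the CH2 level. The quinone methide cascade brings in ring C, and one acid step removes every mask.
5. Stereochemistry: there is no stereocentre. The E alkene comes from the Heck step (syn insertion, syn beta-hydride elimination) and is not touched afterwards.

Key step: step 6

Remark: from compound 3 onward all operations are assumed to run under argon with exclusion of light, because hydroxystilbenes photoisomerise and catechols autoxidise.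

Step 1
Reactants: 1 5-bromoresorcinol (5-bromobenzene-1,3-diol); 2 2-methoxy-4-vinylphenol
Product: 3 isorhapontigenin = (E)-5-(4-hydroxy-3-methoxystyryl)benzene-1,3-diol
Conditions: Pd(OAc)2 (3 mol%), P(o-tol)3 (9 mol%), Et3N (3 equiv), DMF, 100 °C, trace BHT
Reagents that add atoms: none
Why: Mizoroki–Heck reaction in which zerovalent palladium inserts into the C–Br bond of 1 (both hydroxyls are meta to bromine and do not retard this), the aryl group goes to the terminal alkene carbon of 2 by syn insertion, and syn beta-hydride elimination should give the E-stilbene, free phenols being tolerated with P(o-tol)3 and an amine base.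

Step 2
Reactants: 3 isorhapontigenin
Product: 5 (E)-2,4-dihydroxy-6-(4-hydroxy-3-methoxystyryl)benzaldehyde, via aryl iminium chloride 4 (not isolated)
Conditions: POCl3 (1.3 equiv), DMF (3 equiv), MeCN, 0 °C to rt; then H2O, 50 °C
Reagents that add atoms: N,N-dimethylformamide CN(C)C=O; water O
Why: Vilsmeier–Haack formylation in which the chloroiminium ion should attack ring A at C2 (equivalent to C6), para to one hydroxyl and ortho to the other, as 5-substituted resorcinols and 3,5-dioxygenated stilbenes do, while ring B, a singly activated phenol with its para position blocked, is not nucleophilic enough.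

Step 3
Reactants: 5 (E)-2,4-dihydroxy-6-(4-hydroxy-3-methoxystyryl)benzaldehyde
Product: 6 (E)-2,4-bis(tert-butoxycarbonyloxy)-6-[4-(tert-butoxycarbonyloxy)-3-methoxystyryl]benzaldehyde
Conditions: Boc2O (3.6 equiv), i-Pr2NEt (3.6 equiv), DMAP (5 mol%), THF, 0 °C to rt
Reagents that add atoms: di-tert-butyl dicarbonate CC(C)(C)OC(=O)OC(=O)OC(C)(C)C
Why: DMAP-catalysed O-acylation of phenols should carbonate all three hydroxyls, including the hydrogen-bonded one next to the formyl group, which masks the phenols and places the later trigger on O3.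

Step 4
Reactants: 6 tri-O-Boc aldehyde
Product: 7 (E)-{2,4-bis(tert-butoxycarbonyloxy)-6-[4-(tert-butoxycarbonyloxy)-3-methoxystyryl]phenyl}methanol
Conditions: NaBH(OAc)3 (3 equiv), AcOH (5 equiv), THF, rt to 40 °C
Reagents that add atoms: none
Why: Chemoselective aldehyde reduction by an acyloxyborohydride in an acidic medium delivers the carbinol as the neutral alcohol and never as a free alkoxide, so the Boc shift and elimination are not set off early, and the stilbene and the carbonates are inert to this mild hydride.

Step 5
Reactants: 8 4-bromocatechol (4-bromobenzene-1,2-diol)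
Product: 9 4-bromo-1,2-bis(methoxymethoxy)benzene
Conditions: MOMCl (2.6 equiv), i-Pr2NEt (3 equiv), CH2Cl2, 0 °C to rt
Reagents that add atoms: chloromethyl methyl ether COCCl
Why: Williamson-type O-alkylation of both phenols gives base-stable acetal ethers that survive magnesium insertion and leave under the same acid that removes Boc.

Step 6
Reactants: 7 tri-O-Boc benzylic alcohol; 9 4-bromo-1,2-bis(methoxymethoxy)benzene
Product: 14 5,4'-di-O-Boc-3'',4''-di-O-MOM-gnetupendin B (free C3 phenol), via aryl Grignard reagent 10 (not isolated), via magnesium alkoxide 11 (not isolated), via magnesium phenoxide carbonate 12 (not isolated), via ortho-quinone methide 13 (not isolated)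
Conditions: 9 (2.6 equiv), Mg turnings, THF, 40 °C; solution of 10 added to 7, THF, −78 °C to rt; H2O work-up
Reagents that add atoms: none
Why: The first equivalent of 10 deprotonates 7 to alkoxide 11, whose oxygen takes the Boc group from the neighbouring O3 through a six-membered transition state to give phenoxide 12, and this magnesium phenoxide expels tert-butyl carbonate in a 1,4-elimination that turns ring A into ortho-quinone methide 13. The second equivalent of 10 adds its ipso carbon to the exocyclic CH2 of 13 (1,4-addition), which forms the C7–C1'' bond, restores the aromaticity of ring A and sets the C3 phenol free. The closest known reaction type is the base-triggered generation of ortho-quinone methides from O-Boc salicyl alcohols followed by conjugate addition of Grignard reagents; no ring is closed, no stereocentre is formed and the E alkene is a spectator. The site on ring C is fixed by the carbon–magnesium bond (para to one oxygen, meta to the other), which a Friedel–Crafts reaction of catechol could not guarantee. Among the three carbonates only the C3 one has the alkoxide within reach, while the hindered C5 and C4' tert-butyl carbonates should stay on at low temperature and keep rings A and B too electron-poor to compete as nucleophiles for 13. Because the medium is basic and 13 forms slowly in the presence of excess 10, neither dimerisation of 13 nor the cationic 4π (Nazarov-type) closure of C7 onto the styryl double bond, which acid ionisation of such an alcohol invites, should compete.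

Step 7
Reactants: 14 5,4'-di-O-Boc-3'',4''-di-O-MOM-gnetupendin B
Product: 15 gnetupendin B = (E)-4-(3,4-dihydroxybenzyl)-5-(4-hydroxy-3-methoxystyryl)benzene-1,3-diol
Conditions: HCl (3 M in MeOH), MeOH, 0 °C to 35 °C
Reagents that add atoms: none
Why: Acidolysis fragments both tert-butyl carbonates and acetal exchange with methanol removes both MOM ethers in one operation, while the aryl methyl ether and the E alkene should be inert to dilute methanolic HCl and the solvent intercepts the cations.

**Compound list**
1 | 5-bromoresorcinol | Oc1cc(O)cc(Br)c1 | starting material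
2 | 2-methoxy-4-vinylphenol | C=Cc1ccc(O)c(OC)c1 | starting material
3 | isorhapontigenin, (E)-5-(4-hydroxy-3-methoxystyryl)benzene-1,3-diol | COc1cc(/C=C/c2cc(O)cc(O)c2)ccc1O | intermediate
4 | (E)-[2,4-dihydroxy-6-(4-hydroxy-3-methoxystyryl)benzylidene]dimethyliminium chloride | COc1cc(/C=C/c2cc(O)cc(O)c2C=[N+](C)C)ccc1O.[Cl-] | intermediate
5 | (E)-2,4-dihydroxy-6-(4-hydroxy-3-methoxystyryl)benzaldehyde | COc1cc(/C=C/c2cc(O)cc(O)c2C=O)ccc1O | intermediate
6 | (E)-2,4-bis(Boc-oxy)-6-[4-(Boc-oxy)-3-methoxystyryl]benzaldehyde | COc1cc(/C=C/c2cc(OC(=O)OC(C)(C)C)cc(OC(=O)OC(C)(C)C)c2C=O)ccc1OC(=O)OC(C)(C)C | intermediate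
7 | (E)-{2,4-bis(Boc-oxy)-6-[4-(Boc-oxy)-3-methoxystyryl]phenyl}methanol | COc1cc(/C=C/c2cc(OC(=O)OC(C)(C)C)cc(OC(=O)OC(C)(C)C)c2CO)ccc1OC(=O)OC(C)(C)C | intermediate
8 | 4-bromocatechol | Oc1ccc(Br)cc1O | starting material
9 | 4-bromo-1,2-bis(methoxymethoxy)benzene | COCOc1ccc(Br)cc1OCOC | intermediate
10 | [3,4-bis(methoxymethoxy)phenyl]magnesium bromide | COCOc1ccc([Mg]Br)cc1OCOC | intermediate
11 | bromomagnesium alkoxide of 7 | COc1cc(/C=C/c2cc(OC(=O)OC(C)(C)C)cc(OC(=O)OC(C)(C)C)c2CO[Mg]Br)ccc1OC(=O)OC(C)(C)C | intermediate
12 | bromomagnesium C3 phenoxide bearing the C7 tert-butyl carbonate | COc1cc(/C=C/c2cc(OC(=O)OC(C)(C)C)cc(O[Mg]Br)c2COC(=O)OC(C)(C)C)ccc1OC(=O)OC(C)(C)C | intermediate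
13 | 3-(Boc-oxy)-5-[(E)-4-(Boc-oxy)-3-methoxystyryl]-6-methylenecyclohexa-2,4-dien-1-one | C=C1C(=O)C=C(OC(=O)OC(C)(C)C)C=C1/C=C/c2ccc(OC(=O)OC(C)(C)C)c(OC)c2 | intermediate
14 | 5,4'-di-O-Boc-3'',4''-di-O-MOM-gnetupendin B | COc1cc(/C=C/c2cc(OC(=O)OC(C)(C)C)cc(O)c2Cc2ccc(OCOC)c(OCOC)c2)ccc1OC(=O)OC(C)(C)C | intermediate
15 | gnetupendin B | COc1cc(/C=C/c2cc(O)cc(O)c2Cc2ccc(O)c(O)c2)ccc1O | target

**Totals:** 7 steps. The longest linear sequence is 6 steps (1, 2, 3, 4, 6, 7).

**Steps most likely to fail**

**Step 6.** Attack of the Grignard reagent on the aryl carbonates, or self-cycloaddition of the quinone methide, may outrun the conjugate addition.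
- This fallback sets out from 7 and 10 and comes back at 15. It replaces the quinone methide by a palladium-catalysed Negishi cross-coupling.
- Alcohol 7 is brominated under Appel conditions (CBr4, PPh3, CH2Cl2, 0 °C) to the tri-O-Boc benzylic bromide F1.
- Grignard reagent 10 is transmetalated with ZnBr2 in THF to the arylzinc bromide F2.
- The two are coupled with Pd(PPh3)4 (5 mol%) in THF at rt to the tri-O-Boc di-O-MOM diarylmethane F3.
- The conditions of step 7 should convert F3 into 15.

**Step 4.** A premature Boc shift and elimination followed by over-reduction at C7, or slow hydride delivery to the doubly flanked aldehyde, may spoil the reduction.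
- This fallback sets out from 6 and 9 and comes back at 14. It skips the alcohol by running the quinone methide cascade at the aldehyde level with the two nucleophiles in reverse order.
- Bromide 9 is treated with n-BuLi (THF, −78 °C) to give the aryllithium F4, which is added to 6 at −78 °C.
- 1,2-Addition followed by the Boc shift should give the lithium phenoxide benzhydryl carbonate F5, which persists in the cold.
- LiBH4 and MgBr2·OEt2 are then added and the mixture is warmed to 0 °C.
- The aryl-substituted ortho-quinone methide F6 should then be reduced at C7 by hydride as it forms, giving 14.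

**Step 7.** The electron-rich rings may capture tert-butyl cations. Protonation of the stilbene may also be followed by solvent addition or by seven-membered closure from ring C.
- This fallback sets out from 8 and 7 and comes back at 15. It changes the masking of ring C so that the endgame needs no acid.
- Compound 8 is silylated (TBSCl, imidazole, DMF) to 4-bromo-1,2-bis(tert-butyldimethylsilyloxy)benzene F7.
- F7 is converted with Mg in THF into the silyl-protected Grignard reagent F8, which is combined with 7 as in step 6 to give the 3'',4''-di-O-TBS diarylmethane F9.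
- Pyrrolidine in CH2Cl2 at rt removes both aryl carbonates by aminolysis to give 3'',4''-di-O-TBS-gnetupendin B F10.
- Bu4NF buffered with AcOH in THF at 0 °C cleaves the silyl ethers to 15.

**Further compounds**
F1 | step 6 | (E)-2-(bromomethyl)-1,5-bis(Boc-oxy)-3-[4-(Boc-oxy)-3-methoxystyryl]benzene | COc1cc(/C=C/c2cc(OC(=O)OC(C)(C)C)cc(OC(=O)OC(C)(C)C)c2CBr)ccc1OC(=O)OC(C)(C)C
F2 | step 6 | [3,4-bis(methoxymethoxy)phenyl]zinc bromide | COCOc1ccc([Zn]Br)cc1OCOC
F3 | step 6 | 3,5,4'-tri-O-Boc-3'',4''-di-O-MOM-gnetupendin B | COc1cc(/C=C/c2cc(OC(=O)OC(C)(C)C)cc(OC(=O)OC(C)(C)C)c2Cc2ccc(OCOC)c(OCOC)c2)ccc1OC(=O)OC(C)(C)C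
F4 | step 4 | [3,4-bis(methoxymethoxy)phenyl]lithium | [Li]c1ccc(OCOC)c(OCOC)c1
F5 | step 4 | lithium C3 phenoxide bearing the racemic C7 benzhydryl tert-butyl carbonate | COc1cc(/C=C/c2cc(OC(=O)OC(C)(C)C)cc(O[Li])c2C(OC(=O)OC(C)(C)C)c2ccc(OCOC)c(OCOC)c2)ccc1OC(=O)OC(C)(C)C
F6 | step 4 | 6-[3,4-bis(methoxymethoxy)benzylidene]-3-(Boc-oxy)-5-[(E)-4-(Boc-oxy)-3-methoxystyryl]cyclohexa-2,4-dien-1-one | O=C1C=C(OC(=O)OC(C)(C)C)C=C(/C=C/c2ccc(OC(=O)OC(C)(C)C)c(OC)c2)C1=Cc3ccc(OCOC)c(OCOC)c3
F7 | step 7 | 4-bromo-1,2-bis(tert-butyldimethylsilyloxy)benzene | CC(C)(C)[Si](C)(C)Oc1ccc(Br)cc1O[Si](C)(C)C(C)(C)C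
F8 | step 7 | [3,4-bis(tert-butyldimethylsilyloxy)phenyl]magnesium bromide | CC(C)(C)[Si](C)(C)Oc1ccc([Mg]Br)cc1O[Si](C)(C)C(C)(C)C
F9 | step 7 | 5,4'-di-O-Boc-3'',4''-di-O-TBS-gnetupendin B | COc1cc(/C=C/c2cc(OC(=O)OC(C)(C)C)cc(O)c2Cc2ccc(O[Si](C)(C)C(C)(C)C)c(O[Si](C)(C)C(C)(C)C)c2)ccc1OC(=O)OC(C)(C)C
F10 | step 7 | 3'',4''-di-O-TBS-gnetupendin B | COc1cc(/C=C/c2cc(O)cc(O)c2Cc2ccc(O[Si](C)(C)C(C)(C)C)c(O[Si](C)(C)C(C)(C)C)c2)ccc1O
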